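**Retrosynthetic overview**

- The target is the 5,7,4'-tri-O-benzyl ether minus its benzyl groups (hydrogenolysis); ring C, the pyranone, is the only ring that is built, rings A and B being bought as benzenes.
- Feature used: C3 carries nothing but a methoxy group and lies between C4 (the carbonyl on ring A) and C2 (bonded to O1 and to ring B). The O1–C2 bond can therefore pre-exist as an aryl ester of the ring B acid, and C3 with its oxygen can arrive as one carbon from Ph3P=CHOMe.
- Key disconnections, made in one flask: C3–C4 (acylation of the ylide by a salicyloyl chloride) and C2=C3 (intramolecular Wittig olefination of the ester carbonyl).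
- The salicyloyl chloride comes from a ring A 2-hydroxybenzaldehyde by O-aroylation, Pinnick oxidation and chloride formation; the aldehyde comes from phloroglucinol (tribenzyl ether, dibromination, methoxylation, formylation, chelation-controlled mono-debenzylation).
- The ring B acid chloride comes from 2,5-dimethoxyphenol (benzylation, formylation, oxidation, chloride formation).

Key step: step 13

Remark: the target has no stereocentre, so no configuration has to be set anywhere in the route.

**Route**

Step 1
Reactants: 1 phloroglucinol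
Product: 2 1,3,5-tris(benzyloxy)benzene
Conditions: BnBr (3.3 equiv), K2CO3, DMF, rt → 60 °C
Reagents that add atoms: benzyl bromide, BrCc1ccccc1
Why: Williamson O-alkylation of the three phenoxides, in which K2CO3 in DMF favours O- over C-benzylation and the symmetrical triether should crystallise away from C-benzylated by-products.

Step 2
Reactants: 2 1,3,5-tris(benzyloxy)benzene
Product: 3 1,3,5-tris(benzyloxy)-2,4-dibromobenzene
Conditions: NBS (2.05 equiv), CH2Cl2, −20 → 0 °C
Reagents that add atoms: N-bromosuccinimide, O=C1CCC(=O)N1Br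
Why: Electrophilic aromatic bromination of a ring activated by three alkoxy groups, which should stop at the dibromide with two equivalents of NBS because each bromine lowers the reactivity of the ring.

Step 3
Reactants: 3 1,3,5-tris(benzyloxy)-2,4-dibromobenzene
Product: 4 1,3,5-tris(benzyloxy)-2,4-dimethoxybenzene
Conditions: NaOMe (excess), CuI (0.2 equiv), MeOH/DMF, 110 °C
Reagents that add atoms: sodium methoxide, C[O-].[Na+]
Why: Ullmann-type copper-catalysed methoxylation of aryl bromides, the standard way to turn bromopolyalkoxybenzenes into their methoxy analogues, with benzyl ethers inert to methoxide.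

Step 4
Reactants: 4 1,3,5-tris(benzyloxy)-2,4-dimethoxybenzene
Product: 5 2,4,6-tris(benzyloxy)-3,5-dimethoxybenzaldehyde
Conditions: POCl3, DMF, 0 → 70 °C; then H2O
Reagents that add atoms: N,N-dimethylformamide, CN(C)C=O; water, O
Why: Vilsmeier–Haack formylation at the only free ring position, which is ortho to two benzyloxy groups and para to the third, as in the formylation of phloroglucinol triethers.

Step 5
Reactants: 5 2,4,6-tris(benzyloxy)-3,5-dimethoxybenzaldehyde
Product: 6 4,6-bis(benzyloxy)-2-hydroxy-3,5-dimethoxybenzaldehyde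
Conditions: MgBr2·OEt2 (1.2 equiv), toluene/Et2O, 80 °C; then 1 M HCl
Reagents that add atoms: none
Why: Chelation-controlled debenzylation, in which MgBr2 bridges the aldehyde oxygen and an ortho ether oxygen so that bromide cleaves only that benzyl group; the two ortho ethers are equivalent by symmetry, and the para benzyl ether and the methyl ethers lack the chelate.

Step 6
Reactants: 7 2,5-dimethoxyphenol
Product: 8 2-(benzyloxy)-1,4-dimethoxybenzene
Conditions: BnBr, K2CO3, DMF, 60 °C
Reagents that add atoms: benzyl bromide, BrCc1ccccc1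
Why: Williamson ether synthesis on the single phenol.

Step 7
Reactants: 8 2-(benzyloxy)-1,4-dimethoxybenzene
Product: 9 4-(benzyloxy)-2,5-dimethoxybenzaldehyde
Conditions: POCl3, DMF, 0 → 60 °C; then H2O
Reagents that add atoms: N,N-dimethylformamide, CN(C)C=O; water, O
Why: Vilsmeier–Haack formylation para to the benzyloxy group and ortho to a methoxy group, the position at which 1,2,4-trimethoxybenzene is formylated.

Step 8
Reactants: 9 4-(benzyloxy)-2,5-dimethoxybenzaldehyde
Product: 10 4-(benzyloxy)-2,5-dimethoxybenzoic acid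
Conditions: NaClO2, NaH2PO4, 2-methyl-2-butene, t-BuOH/THF/H2O, rt
Reagents that add atoms: sodium chlorite, [O-]Cl=O.[Na+]
Why: Pinnick oxidation of the aldehyde, with 2-methyl-2-butene trapping HOCl so that the electron-rich ring is not chlorinated.

Step 9
Reactants: 10 4-(benzyloxy)-2,5-dimethoxybenzoic acid
Product: 11 4-(benzyloxy)-2,5-dimethoxybenzoyl chloride
Conditions: (COCl)2, DMF (cat.), CH2Cl2, 0 °C → rt; evaporated
Reagents that add atoms: oxalyl chloride, O=C(Cl)C(=O)Cl
Why: Acid chloride formation through the catalytic chloroiminium (Vilsmeier-type) intermediate, mild enough for aryl benzyl and methyl ethers.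

Step 10
Reactants: 6 4,6-bis(benzyloxy)-2-hydroxy-3,5-dimethoxybenzaldehyde; 11 4-(benzyloxy)-2,5-dimethoxybenzoyl chloride
Product: 12 3,5-bis(benzyloxy)-2-formyl-4,6-dimethoxyphenyl 4-(benzyloxy)-2,5-dimethoxybenzoate
Conditions: Et3N, DMAP (cat.), CH2Cl2, 0 °C → rt
Reagents that add atoms: none
Why: O-acylation of the only free hydroxyl with an acid chloride under DMAP nucleophilic catalysis, which overcomes the hydrogen bond to the aldehyde and the ortho crowding; this sets the future O1–C2 bond.

Step 11
Reactants: 12 3,5-bis(benzyloxy)-2-formyl-4,6-dimethoxyphenyl 4-(benzyloxy)-2,5-dimethoxybenzoate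
Product: 13 4,6-bis(benzyloxy)-2-{[4-(benzyloxy)-2,5-dimethoxybenzoyl]oxy}-3,5-dimethoxybenzoic acid
Conditions: NaClO2, NaH2PO4, 2-methyl-2-butene, t-BuOH/THF/H2O, rt
Reagents that add atoms: sodium chlorite, [O-]Cl=O.[Na+]
Why: Pinnick oxidation, whose buffered, weakly acidic medium should leave the aryl ester and the benzyl ethers untouched and which tolerates hindered aromatic aldehydes.

Step 12
Reactants: 13 4,6-bis(benzyloxy)-2-{[4-(benzyloxy)-2,5-dimethoxybenzoyl]oxy}-3,5-dimethoxybenzoic acid
Product: 14 4,6-bis(benzyloxy)-2-{[4-(benzyloxy)-2,5-dimethoxybenzoyl]oxy}-3,5-dimethoxybenzoyl chloride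
Conditions: (COCl)2, DMF (cat.), CH2Cl2, 0 °C → rt; evaporated with toluene, used crude
Reagents that add atoms: oxalyl chloride, O=C(Cl)C(=O)Cl
Why: Acid chloride formation by the chloroiminium-catalysed method, as used for O-acylsalicylic acids such as acetylsalicylic acid.

Step 13
Reactants: 14 4,6-bis(benzyloxy)-2-{[4-(benzyloxy)-2,5-dimethoxybenzoyl]oxy}-3,5-dimethoxybenzoyl chloride; 15 (methoxymethyl)triphenylphosphonium chloride
Product: 18 5,7-bis(benzyloxy)-2-[4-(benzyloxy)-2,5-dimethoxyphenyl]-3,6,8-trimethoxy-4H-chromen-4-one, via (methoxymethylidene)triphenylphosphorane 16 (not isolated), via acyl(methoxy)phosphorane 17 (not isolated)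
Conditions: 15 (2.2 equiv), NaN(SiMe3)2 (2.1 equiv), THF, 0 °C; 14 in THF added at −78 °C, then rt; then toluene, 110 °C
Reagents that add atoms: none
Why: Proposed new method: ylide 16 is C-acylated by the acid chloride of 14 (bond C3–C4) and a second equivalent of 16 takes the now acidic proton, giving the stabilised acyl(methoxy)phosphorane 17, whose ylide carbon on heating adds to the aryl ester carbonyl five atoms away; the oxaphosphetane then collapses to C2=C3 and Ph3P=O. The closest known reaction type is the flavone synthesis in which an ortho-acylphosphorane, made from an O-aroylsalicylic acid derivative and an unsubstituted or silyl-substituted methylene ylide, olefinates the neighbouring aryl ester intramolecularly; what has not been shown is the methoxy group on the ylide carbon. That group should help and not hinder, since lone-pair repulsion makes an alkoxy-substituted stabilised ylide more nucleophilic than its parent (such ylides olefinate aldehydes readily), while the extra bulk is offset by the intramolecular, six-membered delivery. Ring C is closed at carbon as a six-membered ring (6-exo-trig addition of C3 to the ester C=O, then loss of Ph3P=O), with the O1–C2 bond already in place; no stereocentre is formed. The step needs chemoselectivity, attack of 16 on the acid chloride and not on the aryl ester, which the far higher electrophilicity of the chloride at −78 °C and the ortho-flanked, hindered ester should secure; there is only one ester, so the closure has a single course, and no phenol or other acidic group is present to quench the ylide.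

Step 14
Reactants: 18 5,7-bis(benzyloxy)-2-[4-(benzyloxy)-2,5-dimethoxyphenyl]-3,6,8-trimethoxy-4H-chromen-4-one
Product: 19 5,7,4'-trihydroxy-3,6,8,2',5'-pentamethoxyflavone
Conditions: H2 (1 atm), 10% Pd/C, EtOAc/MeOH, rt
Reagents that add atoms: none
Why: Catalytic hydrogenolysis of the three aryl benzyl ethers, which should leave the methyl ethers and the tetrasubstituted C2=C3 bond of the chromone intact at ambient pressure.

**Compound list**

1 | phloroglucinol | Oc1cc(O)cc(O)c1 | starting material
2 | 1,3,5-tris(benzyloxy)benzene | c1ccc(COc2cc(OCc3ccccc3)cc(OCc3ccccc3)c2)cc1 | intermediate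
3 | 1,3,5-tris(benzyloxy)-2,4-dibromobenzene | Brc1c(OCc2ccccc2)cc(OCc2ccccc2)c(Br)c1OCc1ccccc1 | intermediate
4 | 1,3,5-tris(benzyloxy)-2,4-dimethoxybenzene | COc1c(OCc2ccccc2)cc(OCc2ccccc2)c(OC)c1OCc1ccccc1 | intermediate
5 | 2,4,6-tris(benzyloxy)-3,5-dimethoxybenzaldehyde | COc1c(OCc2ccccc2)c(C=O)c(OCc2ccccc2)c(OC)c1OCc1ccccc1 | intermediate
6 | 4,6-bis(benzyloxy)-2-hydroxy-3,5-dimethoxybenzaldehyde | COc1c(O)c(C=O)c(OCc2ccccc2)c(OC)c1OCc1ccccc1 | intermediate
7 | 2,5-dimethoxyphenol | COc1ccc(OC)c(O)c1 | starting material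
8 | 2-(benzyloxy)-1,4-dimethoxybenzene | COc1ccc(OC)c(OCc2ccccc2)c1 | intermediate
9 | 4-(benzyloxy)-2,5-dimethoxybenzaldehyde | COc1cc(OCc2ccccc2)c(OC)cc1C=O | intermediate
10 | 4-(benzyloxy)-2,5-dimethoxybenzoic acid | COc1cc(OCc2ccccc2)c(OC)cc1C(=O)O | intermediate
11 | 4-(benzyloxy)-2,5-dimethoxybenzoyl chloride | COc1cc(OCc2ccccc2)c(OC)cc1C(=O)Cl | intermediate
12 | 3,5-bis(benzyloxy)-2-formyl-4,6-dimethoxyphenyl 4-(benzyloxy)-2,5-dimethoxybenzoate | COc1c(OCc2ccccc2)c(OC)c(OC(=O)c2cc(OC)c(OCc3ccccc3)cc2OC)c(C=O)c1OCc1ccccc1 | intermediate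
13 | 4,6-bis(benzyloxy)-2-{[4-(benzyloxy)-2,5-dimethoxybenzoyl]oxy}-3,5-dimethoxybenzoic acid | COc1c(OCc2ccccc2)c(OC)c(OC(=O)c2cc(OC)c(OCc3ccccc3)cc2OC)c(C(=O)O)c1OCc1ccccc1 | intermediate
14 | 4,6-bis(benzyloxy)-2-{[4-(benzyloxy)-2,5-dimethoxybenzoyl]oxy}-3,5-dimethoxybenzoyl chloride | COc1c(OCc2ccccc2)c(OC)c(OC(=O)c2cc(OC)c(OCc3ccccc3)cc2OC)c(C(=O)Cl)c1OCc1ccccc1 | intermediate
15 | (methoxymethyl)triphenylphosphonium chloride | COC[P+](c1ccccc1)(c1ccccc1)c1ccccc1.[Cl-] | starting material
16 | (methoxymethylidene)triphenylphosphorane | COC=P(c1ccccc1)(c1ccccc1)c1ccccc1 | intermediate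
17 | 3,5-bis(benzyloxy)-4,6-dimethoxy-2-[methoxy(triphenyl-λ5-phosphanylidene)acetyl]phenyl 4-(benzyloxy)-2,5-dimethoxybenzoate (acyl(methoxy)phosphorane) | COC(C(=O)c1c(OC(=O)c2cc(OC)c(OCc3ccccc3)cc2OC)c(OC)c(OCc2ccccc2)c(OC)c1OCc1ccccc1)=P(c1ccccc1)(c1ccccc1)c1ccccc1 | intermediate
18 | 5,7-bis(benzyloxy)-2-[4-(benzyloxy)-2,5-dimethoxyphenyl]-3,6,8-trimethoxy-4H-chromen-4-one | COc1c(OCc2ccccc2)c(OC)c2oc(-c3cc(OC)c(OCc4ccccc4)cc3OC)c(OC)c(=O)c2c1OCc1ccccc1 | intermediate
19 | 5,7,4'-trihydroxy-3,6,8,2',5'-pentamethoxyflavone | COc1cc(-c2oc3c(OC)c(O)c(OC)c(O)c3c(=O)c2OC)c(OC)cc1O | target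

**Step count and risks**

Total step count: 14. Longest linear sequence: 10 steps (steps 1–5 and 10–14, from phloroglucinol).

Steps most likely to fail:

1. Step 13 (proposed new method). The acylation at the di-ortho-substituted aroyl chloride may be slow enough for the ylide to attack the aryl ester or decompose. The fully substituted, methoxy-bearing ylide carbon of 17 may also fail to add to the hindered ester carbonyl, so that acyl transfer to the enolate oxygen or thermal breakdown takes over. Fallback by known chemistry, setting out from 14: the parent ylide methylidenetriphenylphosphorane F1 (2.1 equiv, from Ph3PCH3Br and NaN(SiMe3)2 in THF) is acylated at −78 °C to 3,5-bis(benzyloxy)-4,6-dimethoxy-2-[(triphenyl-λ5-phosphanylidene)acetyl]phenyl 4-(benzyloxy)-2,5-dimethoxybenzoate F2. In toluene at 110 °C this should close, by the demonstrated form of the ester Wittig reaction, to 5,7-bis(benzyloxy)-2-[4-(benzyloxy)-2,5-dimethoxyphenyl]-6,8-dimethoxy-4H-chromen-4-one F3. The C3 oxygen is then introduced after ring closure: lithiation at C3 with LiN(iPr)2 (THF, −78 °C) and trapping with B(OMe)3 gives dimethyl {5,7-bis(benzyloxy)-2-[4-(benzyloxy)-2,5-dimethoxyphenyl]-6,8-dimethoxy-4-oxo-4H-chromen-3-yl}boronate F4 (not isolated). Oxidation with H2O2/AcOH gives 5,7-bis(benzyloxy)-2-[4-(benzyloxy)-2,5-dimethoxyphenyl]-3-hydroxy-6,8-dimethoxy-4H-chromen-4-one F5, and O-methylation (MeI, K2CO3, acetone) comes back to the route at 18.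

2. Step 3. Substitution at bromides flanked by two benzyloxy groups may stay incomplete, and reductive loss of bromine may compete, giving mono-methoxy and debrominated material. Fallback, setting out from 3: palladium-catalysed hydroxylation (Pd2(dba)3, tBuXPhos, KOH, dioxane/H2O, 100 °C) to 2,4,6-tris(benzyloxy)benzene-1,3-diol F6, then O-methylation (MeI, K2CO3, DMF), which comes back to the route at 4.

3. Step 5. Cleavage may run on to the second ortho benzyl ether, or stall before completion, so that the single phenol is not obtained cleanly. Fallback, setting out from 5: all three benzyl ethers are removed (BCl3, pentamethylbenzene, CH2Cl2, −78 °C) to give 2,4,6-trihydroxy-3,5-dimethoxybenzaldehyde F7. Benzylation with two equivalents of BnBr (K2CO3, DMF, rt) should then take the para hydroxyl and one ortho hydroxyl, the last ortho hydroxyl being held back by its hydrogen bond to the aldehyde; this comes back to the route at 6.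

**Further compounds**

F1 | step 13 | methylidenetriphenylphosphorane | C=P(c1ccccc1)(c1ccccc1)c1ccccc1
F2 | step 13 | 3,5-bis(benzyloxy)-4,6-dimethoxy-2-[(triphenyl-λ5-phosphanylidene)acetyl]phenyl 4-(benzyloxy)-2,5-dimethoxybenzoate | O=C(C=P(c1ccccc1)(c1ccccc1)c1ccccc1)c1c(OC(=O)c2cc(OC)c(OCc3ccccc3)cc2OC)c(OC)c(OCc2ccccc2)c(OC)c1OCc1ccccc1
F3 | step 13 | 5,7-bis(benzyloxy)-2-[4-(benzyloxy)-2,5-dimethoxyphenyl]-6,8-dimethoxy-4H-chromen-4-one | COc1c(OCc2ccccc2)c(OC)c2oc(-c3cc(OC)c(OCc4ccccc4)cc3OC)cc(=O)c2c1OCc1ccccc1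
F4 | step 13 | dimethyl {5,7-bis(benzyloxy)-2-[4-(benzyloxy)-2,5-dimethoxyphenyl]-6,8-dimethoxy-4-oxo-4H-chromen-3-yl}boronate | COB(OC)c1c(-c2cc(OC)c(OCc3ccccc3)cc2OC)oc2c(OC)c(OCc3ccccc3)c(OC)c(OCc3ccccc3)c2c1=O
F5 | step 13 | 5,7-bis(benzyloxy)-2-[4-(benzyloxy)-2,5-dimethoxyphenyl]-3-hydroxy-6,8-dimethoxy-4H-chromen-4-one | COc1c(OCc2ccccc2)c(OC)c2oc(-c3cc(OC)c(OCc4ccccc4)cc3OC)c(O)c(=O)c2c1OCc1ccccc1
F6 | step 3 | 2,4,6-tris(benzyloxy)benzene-1,3-diol | Oc1c(OCc2ccccc2)cc(OCc2ccccc2)c(O)c1OCc1ccccc1
F7 | step 5 | 2,4,6-trihydroxy-3,5-dimethoxybenzaldehyde | O=Cc1c(O)c(OC)c(O)c(OC)c1O
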